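Minutes: one flask.

all flasks: Sbt 0.050 M
- beta: Rgt 0.050 M; Bse 0.15 M; Spx2 5 mM; the very flask that is asked about, followed so far
- flask: Rgt 0.0500 M; Bse 0.150 M; Spx2 5.00 mM; time 10 h

beta run (percent of the Sbt charged)

| time / min | Sbt / % | Prd / % |
|---|---|---|
| 10.0 | 97.3 | 1.0 |
| 20.0 | 96.2 | 0.9 |
| 30.0 | 93.3 | 1.4 |
| 40.0 | 92.0 | 2.6 |
| 50.0 | 89.7 | 3.7 |
| 60.0 | 87.7 | 3.5 |
| 80.0 | 85.4 | 4.4 |

(scatter of a reading: 0.5 percentage points)

- Spx is the free proton; pH is minus the decimal logarithm of its molar concentration
- percentages count the Sbt that a species holds: one Prd2 counts as two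
- the earlier runs were read with a standard deviation of 0.5 percentage points
- steps under discussion: Sbt + Rgt -> Spx + Prd + Lvg; Rgt2 <-> Rgt + Spx; Spx2 <-> Bse + Spx; Prd <-> Sdp; 2 Sbt -> Prd2
- the earlier runs do not show the pH; that part of a forecast is a guess

1. part of the Sbt that has reacted at 10 h
2. pH of the solution at 10 h

The first chemist took the last beta reading, at 80.0 min. She argued that if Sbt fell as a second-order species, the inverse of the fraction left, less one, would grow evenly with time, which gave a constant of 0.128 h⁻¹ and, at 10 h, a fraction left of 43.8%, so 56.2% reacted.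

The second chemist objected. Prd held 30.1% of that loss, as a reading with a scatter of 0.5 percentage points on each point. He named this the Rgt share, the part of the Sbt loss that runs through Rgt, a selectivity towards Prd. The remainder he gave to Prd2, which follows Sbt squared, whereas the Prd step follows Sbt times Rgt.

He then put her answer back in. With equal charges, Rgt loses the share of what Sbt loses, so Rgt keeps 83.1%, more than Sbt, with none of it set aside as Rgt2. Averaging the Rgt-to-Sbt ratio between start and end, he multiplied her constant by a lift of 1.13.

The second round gave 59.3% reacted, and the meeting committed to that. The runs show no pH, so any figure for it is a guess.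

The forecast stood at 59% (49% to 72%) and pH 8 (5.8 to 10), noting that “the absolute pH is a guess”.

The flask gives 60.0% reacted and pH 4.74, from these steps:

    Sbt + Rgt → Spx + Prd + Lvg (k = 0.0144 M⁻¹ min⁻¹)
    Rgt2 ⇌ Rgt + Spx, settled at all times (K = 2.00 × 10⁻⁴ M)
    Spx2 ⇌ Bse + Spx, settled at all times (K = 2.00 × 10⁻⁴ M)
    Prd ⇌ Sdp (K = 28.0, k = 3.19 × 10⁻⁴ min⁻¹)
    2 Sbt → Prd2 (k = 0.0151 M⁻¹ min⁻¹)

At 10.0 h this flask holds Sbt at 40% of its charge and free Rgt at 71%, less Sbt than Rgt. With the Rgt share, those two fractions give a lift of 1.12, where the meeting had 1.13. The same two rounds for the neighbour read at 25 h, all amounts held, give 81.1% reacted, and that neighbour stands at 81.6%.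

The earlier runs and the new flask were generated by integration with constants of no real substance; scatter was added.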